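**Plan**

1. Retrosynthesis (decalin locants as in the name of 25): the hydroxy-methoxy-quinone is unmasked last from a 2,3,5,6-tetramethoxyphenyl group. A temporary ketone is then placed at C-4 and the C-4a–C-5 bond is cut (retro-Conia-ene) to give a silyl enol ether with a pent-4-ynyl chain on C-8a.
2. Further cuts: the C-8a–C-8 bond (conjugate addition to a 2-methylcyclohexenone), a 1,3-carbonyl transposition back to a 2,2,3-trisubstituted cyclohexanone, the two C–CH3 bonds at C-1 and C-2 (asymmetric conjugate addition, then enolate methylation) and the ArCH2–ring bond (Negishi coupling).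
3. Forward order: the arene is present from the start, the cyclohexane ring C-1/C-2/C-3/C-4/C-4a/C-8a comes from 2-iodocyclohexenone and is decorated, the chain is joined, and the methylenecyclohexane ring C-4a/C-5/C-6/C-7/C-8/C-8a is closed last. Deoxygenation at C-4 and quinone formation follow.
4. Enabling feature: the =CH2-bearing C-5 is bonded to the fully substituted, methyl-bearing C-4a, which is α to C-4 of the other carbocycle. With C-4 as C=O, C-4a is an enol carbon and C-5=CH2 is the trace of a terminal alkyne, so one 6-exo-dig Conia-ene closure makes the quaternary centre, the cis ring fusion and the exocyclic alkene.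
5. Stereochemistry: C-2 from the chiral copper catalyst; C-1 from enolate methylation trans to the C-2 methyl; C-8a from axial cuprate attack anti to the arylmethyl group and trans to the C-2 methyl; C-4a from the tether (cis fusion).

Key step: step 11

Remark: Ar = 2,3,5,6-tetramethoxyphenyl; 1, 5 and 15 are taken as purchased; in step 4 the ligand antipode is the one that leads to the 3R centre.

**Route**

Step 1
Reactants: 1 1,2,4,5-tetramethoxybenzene
Product: 3 (2,3,5,6-tetramethoxyphenyl)methanol, via aryllithium 2 (not isolated)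
Conditions: n-BuLi, THF, 0 °C; (CH2O)n, 0 → 25 °C; H2O
Reagents that add atoms: paraformaldehyde (reacts as formaldehyde), C=O
Why: Directed ortho-lithiation between two methoxy groups (both ring C–H positions of 1 are equivalent) followed by hydroxymethylation of the aryllithium with formaldehyde.

Step 2
Reactants: 3 (2,3,5,6-tetramethoxyphenyl)methanol
Product: 4 3-(chloromethyl)-1,2,4,5-tetramethoxybenzene
Conditions: SOCl2, pyridine, CH2Cl2, 0 °C
Reagents that add atoms: thionyl chloride, ClS(Cl)=O
Why: Chlorination of an electron-rich benzylic alcohol through its chlorosulfite; the chloride is chosen over the bromide because it should insert zinc without homocoupling.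

Step 3
Reactants: 4 3-(chloromethyl)-1,2,4,5-tetramethoxybenzene; 5 2-iodocyclohex-2-en-1-one
Product: 7 2-(ArCH2)cyclohex-2-en-1-one, via benzylzinc chloride 6 (not isolated)
Conditions: Zn dust, LiCl, THF, 25 °C; then 5, Pd(OAc)2 (2 mol %), SPhos (4 mol %), THF, 25 °C
Reagents that add atoms: none
Why: Zinc insertion into the benzylic chloride and Negishi coupling with the α-iodoenone under zerovalent palladium catalysis, a standard sp3–sp2 coupling that leaves the enone untouched.

Step 4
Reactants: 7 2-(ArCH2)cyclohex-2-en-1-one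
Product: 9 (2R,3R)-2,3-dimethyl-2-(ArCH2)cyclohexan-1-one, via magnesium enolate 8 (not isolated)
Conditions: MeMgBr, CuBr·SMe2 (5 mol %), Josiphos-type ferrocenyl diphosphine (6 mol %), t-BuOMe, –78 °C; then MeI, DMPU, –78 → 0 °C
Reagents that add atoms: methylmagnesium bromide, C[Mg]Br; iodomethane, CI
Why: Copper-catalysed asymmetric conjugate addition sets the tertiary centre under ligand control, and the magnesium enolate is then methylated on the face opposite the new methyl group (held pseudoaxial by allylic strain with the arylmethyl group), which should set the quaternary centre with the two methyl groups trans.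

Step 5
Reactants: 9 (2R,3R)-2,3-dimethyl-2-(ArCH2)cyclohexan-1-one
Product: 10 2,4,6-triisopropylbenzenesulfonylhydrazone of 9
Conditions: 2,4,6-(i-Pr)3C6H2SO2NHNH2, HCl (cat.), MeCN, 25 °C
Reagents that add atoms: 2,4,6-tri(propan-2-yl)benzenesulfonohydrazide, CC(C)c1cc(C(C)C)c(S(=O)(=O)NN)c(C(C)C)c1
Why: Acid-catalysed hydrazone formation; the ketone has α-hydrogens on one side only, so the N–N bond should lie syn to that CH2 group, as the Shapiro reaction requires.

Step 6
Reactants: 10 2,4,6-triisopropylbenzenesulfonylhydrazone of 9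
Product: 13 (3R,4R)-1,3,4-trimethyl-3-(ArCH2)cyclohex-1-ene, via methylated hydrazone salt 11 (not isolated), via vinyllithium 12 (not isolated)
Conditions: n-BuLi (2.05 equiv), THF, –78 °C; MeI (1.0 equiv), –78 °C; n-BuLi (1.5 equiv), –78 → 0 °C; H2O
Reagents that add atoms: iodomethane, CI
Why: Alkylative Shapiro reaction in which the syn dianion is C-methylated, a further equivalent of base removes the remaining α-hydrogen (the other α-carbon is quaternary, so the regiochemistry is forced), and loss of sulfinate and N2 gives the vinyllithium that is protonated on work-up; no stereocentre is touched.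

Step 7
Reactants: 13 (3R,4R)-1,3,4-trimethyl-3-(ArCH2)cyclohex-1-ene
Product: 14 (4R,5R)-2,4,5-trimethyl-4-(ArCH2)cyclohex-2-en-1-one
Conditions: Rh2(cap)4 (cap = caprolactamate, 1 mol %), t-BuOOH (5 equiv), K2CO3, CH2Cl2, 25 °C
Reagents that add atoms: tert-butyl hydroperoxide, CC(C)(C)OO
Why: Allylic oxidation by tert-butylperoxyl radicals, in which the only ring allylic C–H bonds are on the CH2 next to the methyl-bearing alkene carbon (the other allylic ring carbon is quaternary) and oxygen should enter at that unhindered terminus and not at the neopentyl one, giving the 2-methyl enone.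

Step 8
Reactants: 14 (4R,5R)-2,4,5-trimethyl-4-(ArCH2)cyclohex-2-en-1-one; 15 (5-chloropent-1-yn-1-yl)trimethylsilane
Product: 17 (3S,4R,5R)-trimethylsilyl enol ether of 2,4,5-trimethyl-4-(ArCH2)-3-[5-(trimethylsilyl)pent-4-yn-1-yl]cyclohexan-1-one with the C-1/C-2 double bond, via Grignard reagent 16 (not isolated)
Conditions: 15, Mg, THF, 50 °C; then 14, CuBr·SMe2 (10 mol %), Me3SiCl, HMPA, THF, –78 → –40 °C; Et3N, aq. NaHCO3
Reagents that add atoms: chlorotrimethylsilane, C[Si](C)(C)Cl
Why: Copper-catalysed, Me3SiCl-accelerated conjugate addition in which the alkyl group should enter axially at the β-carbon, anti to the axial arylmethyl group on the neighbouring quaternary carbon and trans to the C-5 methyl group, while the enolate is trapped as the regiodefined tetrasubstituted silyl enol ether.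

Step 9
Reactants: 17 trimethylsilyl enol ether from step 8
Product: 19 triisopropylsilyl enol ether with the same skeleton and C-silylated alkyne, via lithium enolate 18 (not isolated)
Conditions: MeLi (1.05 equiv), THF, 0 °C; then i-Pr3SiOTf, –78 → 0 °C
Reagents that add atoms: triisopropylsilyl trifluoromethanesulfonate, CC(C)[Si](OS(=O)(=O)C(F)(F)F)(C(C)C)C(C)C
Why: Methyllithium cleaves the O–SiMe3 bond to the lithium enolate without moving the double bond, and O-silylation with the silyl triflate gives an enol ether robust enough for the next two steps; the alkynyl C–SiMe3 bond should survive at 0 °C.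

Step 10
Reactants: 19 triisopropylsilyl enol ether with C-silylated alkyne
Product: 20 {[(3S,4R,5R)-2,4,5-trimethyl-3-(pent-4-yn-1-yl)-4-(ArCH2)cyclohex-1-en-1-yl]oxy}tri(propan-2-yl)silane
Conditions: K2CO3 (0.3 equiv), MeOH/THF, 25 °C
Reagents that add atoms: none
Why: Base-catalysed methanolysis of the alkynyl C–Si bond, to which the hindered triisopropylsilyl enol ether should be inert.

Step 11
Reactants: 20 {[(3S,4R,5R)-2,4,5-trimethyl-3-(pent-4-yn-1-yl)-4-(ArCH2)cyclohex-1-en-1-yl]oxy}tri(propan-2-yl)silane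
Product: 21 (3R,4R,4aS,8aR)-3,4,8a-trimethyl-8-methylidene-4-(ArCH2)-3,4,4a,5,6,7,8,8a-octahydronaphthalen-1(2H)-one (cis-fused)
Conditions: [(t-Bu)2(o-biphenyl)P]Au(NCMe)SbF6 (5 mol %), MeOH (2 equiv), CH2Cl2, 25 °C
Reagents that add atoms: none
Why: The cationic monovalent gold complex binds the terminal alkyne, the tetrasubstituted enol ether carbon (the future C-4a of the target) attacks the internal alkyne carbon anti to gold, and methanol then takes the silyl group from the oxocarbenium ion and protonates the vinyl–gold bond, which leaves the helper ketone and the exocyclic methylene. The closest known reaction type is the gold-catalysed Conia-ene-type carbocyclisation of alkynyl silyl enol ethers. The one ring that closes, the methylenecyclohexane ring, does so in the 6-exo-dig mode. The one new stereocentre, the quaternary ring-fusion carbon, is controlled by the adjacent ring-fusion CH stereocentre through the tether: allylic 1,2-strain with the vinylic methyl group holds the pentynyl chain pseudoaxial, on the face away from the axial arylmethyl group, so it can reach only that face of the enol ether and the fusion should be cis, with the angular methyl and the ring-fusion hydrogen on the same side. The step needs exo and not 7-endo closure, which the terminal alkyne secures by taking the nucleophile at its internal carbon; it needs bond formation at the methyl-bearing α-carbon, which the enol ether fixed in step 8 secures; and it needs cyclisation faster than protodesilylation, which the hindered triisopropylsilyl group and the nearly neutral medium secure.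

Step 12
Reactants: 21 cis-fused decalinone from step 11
Product: 23 3-{[(1R,2R,4aR,8aS)-1,2,4a-trimethyl-5-methylidenedecahydronaphthalen-1-yl]methyl}-1,2,4,5-tetramethoxybenzene, via hydrazone 22 (not isolated)
Conditions: N2H4·H2O, KOH, diethylene glycol, 130 °C, then 200 °C with removal of water, under argon
Reagents that add atoms: none
Why: Wolff–Kishner reduction (Huang–Minlon procedure) removes the helper carbonyl through the hydrazone anion and loss of N2; the ketone has a quaternary α-carbon on one side and no epimerisable stereocentre, and the isolated 1,1-disubstituted alkene and the aryl methyl ethers should be inert to hydroxide in glycol.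

Step 13
Reactants: 23 tetramethoxyarene from step 12
Product: 24 2,5-dimethoxy-3-{[(1R,2R,4aR,8aS)-1,2,4a-trimethyl-5-methylidenedecahydronaphthalen-1-yl]methyl}cyclohexa-2,5-diene-1,4-dione
Conditions: (NH4)2Ce(NO3)6 (2.5 equiv), MeCN/H2O, 0 °C
Reagents that add atoms: water, O
Why: Oxidative demethylation of a para-dimethoxy pair gives the 2,5-dimethoxy-1,4-benzoquinone (both para pairs of the symmetric arene lead to the same quinone), and the isolated alkene should not be oxidised under these conditions.

Step 14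
Reactants: 24 dimethoxyquinone from step 13
Product: 25 2-hydroxy-5-methoxy-3-{[(1R,2R,4aR,8aS)-1,2,4a-trimethyl-5-methylidenedecahydronaphthalen-1-yl]methyl}cyclohexa-2,5-diene-1,4-dione (target)
Conditions: KOH (2 M aq.), MeOH, 25 °C; then HCl (1 M)
Reagents that add atoms: potassium hydroxide, [K+].[OH-]
Why: Addition–elimination of hydroxide at a vinylogous ester carbon, in which the methoxy group flanked by the alkyl substituent and a carbonyl is twisted out of conjugation and should be exchanged in preference, as is usual for 3-alkyl-2,5-dimethoxybenzoquinones, while the resulting vinylogous carboxylate resists a second exchange.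

**Compound list**

1 | 1,2,4,5-tetramethoxybenzene | COc1cc(OC)c(OC)cc1OC | starting material
2 | (2,3,5,6-tetramethoxyphenyl)lithium | [Li]c1c(OC)c(OC)cc(OC)c1OC | intermediate
3 | (2,3,5,6-tetramethoxyphenyl)methanol | OCc1c(OC)c(OC)cc(OC)c1OC | intermediate
4 | 3-(chloromethyl)-1,2,4,5-tetramethoxybenzene | ClCc1c(OC)c(OC)cc(OC)c1OC | intermediate
5 | 2-iodocyclohex-2-en-1-one | O=C1CCCC=C1I | starting material
6 | chloro[(2,3,5,6-tetramethoxyphenyl)methyl]zinc | Cl[Zn]Cc1c(OC)c(OC)cc(OC)c1OC | intermediate
7 | 2-[(2,3,5,6-tetramethoxyphenyl)methyl]cyclohex-2-en-1-one | O=C1CCCC=C1Cc2c(OC)c(OC)cc(OC)c2OC | intermediate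
8 | bromomagnesium (3R)-3-methyl-2-[(2,3,5,6-tetramethoxyphenyl)methyl]cyclohex-1-en-1-olate | Br[Mg]OC1=C(Cc2c(OC)c(OC)cc(OC)c2OC)[C@H](C)CCC1 | intermediate
9 | (2R,3R)-2,3-dimethyl-2-[(2,3,5,6-tetramethoxyphenyl)methyl]cyclohexan-1-one | O=C1[C@](C)(Cc2c(OC)c(OC)cc(OC)c2OC)[C@H](C)CCC1 | intermediate
10 | N'-{(2R,3R)-2,3-dimethyl-2-[(2,3,5,6-tetramethoxyphenyl)methyl]cyclohexylidene}-2,4,6-tri(propan-2-yl)benzenesulfonohydrazide | CC(C)c1cc(C(C)C)c(S(=O)(=O)NN=C2[C@](C)(Cc3c(OC)c(OC)cc(OC)c3OC)[C@H](C)CCC2)c(C(C)C)c1 | intermediate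
11 | N-lithio salt of N'-{(2R,3R,6RS)-2,3,6-trimethyl-2-[(2,3,5,6-tetramethoxyphenyl)methyl]cyclohexylidene}-2,4,6-tri(propan-2-yl)benzenesulfonohydrazide | CC(C)c1cc(C(C)C)c(S(=O)(=O)N([Li])N=C2[C@](C)(Cc3c(OC)c(OC)cc(OC)c3OC)[C@H](C)CCC2C)c(C(C)C)c1 | intermediate
12 | {(5R,6R)-2,5,6-trimethyl-6-[(2,3,5,6-tetramethoxyphenyl)methyl]cyclohex-1-en-1-yl}lithium | CC1=C([Li])[C@](C)(Cc2c(OC)c(OC)cc(OC)c2OC)[C@H](C)CC1 | intermediate
13 | (3R,4R)-1,3,4-trimethyl-3-[(2,3,5,6-tetramethoxyphenyl)methyl]cyclohex-1-ene | CC1=C[C@](C)(Cc2c(OC)c(OC)cc(OC)c2OC)[C@H](C)CC1 | intermediate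
14 | (4R,5R)-2,4,5-trimethyl-4-[(2,3,5,6-tetramethoxyphenyl)methyl]cyclohex-2-en-1-one | CC1=C[C@](C)(Cc2c(OC)c(OC)cc(OC)c2OC)[C@H](C)CC1=O | intermediate
15 | (5-chloropent-1-yn-1-yl)trimethylsilane | C[Si](C)(C)C#CCCCCl | starting material
16 | chloro[5-(trimethylsilyl)pent-4-yn-1-yl]magnesium | C[Si](C)(C)C#CCCC[Mg]Cl | intermediate
17 | trimethyl({(3S,4R,5R)-2,4,5-trimethyl-4-[(2,3,5,6-tetramethoxyphenyl)methyl]-3-[5-(trimethylsilyl)pent-4-yn-1-yl]cyclohex-1-en-1-yl}oxy)silane | C[Si](C)(C)OC1=C(C)[C@@H](CCCC#C[Si](C)(C)C)[C@](C)(Cc2c(OC)c(OC)cc(OC)c2OC)[C@H](C)C1 | intermediate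
18 | lithium (3S,4R,5R)-2,4,5-trimethyl-4-[(2,3,5,6-tetramethoxyphenyl)methyl]-3-[5-(trimethylsilyl)pent-4-yn-1-yl]cyclohex-1-en-1-olate | [Li]OC1=C(C)[C@@H](CCCC#C[Si](C)(C)C)[C@](C)(Cc2c(OC)c(OC)cc(OC)c2OC)[C@H](C)C1 | intermediate
19 | tri(propan-2-yl)({(3S,4R,5R)-2,4,5-trimethyl-4-[(2,3,5,6-tetramethoxyphenyl)methyl]-3-[5-(trimethylsilyl)pent-4-yn-1-yl]cyclohex-1-en-1-yl}oxy)silane | CC(C)[Si](OC1=C(C)[C@@H](CCCC#C[Si](C)(C)C)[C@](C)(Cc2c(OC)c(OC)cc(OC)c2OC)[C@H](C)C1)(C(C)C)C(C)C | intermediate
20 | ({(3S,4R,5R)-2,4,5-trimethyl-3-(pent-4-yn-1-yl)-4-[(2,3,5,6-tetramethoxyphenyl)methyl]cyclohex-1-en-1-yl}oxy)tri(propan-2-yl)silane | CC(C)[Si](OC1=C(C)[C@@H](CCCC#C)[C@](C)(Cc2c(OC)c(OC)cc(OC)c2OC)[C@H](C)C1)(C(C)C)C(C)C | intermediate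
21 | (3R,4R,4aS,8aR)-3,4,8a-trimethyl-8-methylidene-4-[(2,3,5,6-tetramethoxyphenyl)methyl]-3,4,4a,5,6,7,8,8a-octahydronaphthalen-1(2H)-one | C=C1CCC[C@H]2[C@](C)(Cc3c(OC)c(OC)cc(OC)c3OC)[C@H](C)CC(=O)[C@@]12C | intermediate
22 | hydrazone of 21 | C=C1CCC[C@H]2[C@](C)(Cc3c(OC)c(OC)cc(OC)c3OC)[C@H](C)CC(=NN)[C@@]12C | intermediate
23 | 3-{[(1R,2R,4aR,8aS)-1,2,4a-trimethyl-5-methylidenedecahydronaphthalen-1-yl]methyl}-1,2,4,5-tetramethoxybenzene | C=C1CCC[C@H]2[C@](C)(Cc3c(OC)c(OC)cc(OC)c3OC)[C@H](C)CC[C@@]12C | intermediate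
24 | 2,5-dimethoxy-3-{[(1R,2R,4aR,8aS)-1,2,4a-trimethyl-5-methylidenedecahydronaphthalen-1-yl]methyl}cyclohexa-2,5-diene-1,4-dione | C=C1CCC[C@H]2[C@](C)(CC3=C(OC)C(=O)C=C(OC)C3=O)[C@H](C)CC[C@@]12C | intermediate
25 | 2-hydroxy-5-methoxy-3-{[(1R,2R,4aR,8aS)-1,2,4a-trimethyl-5-methylidenedecahydronaphthalen-1-yl]methyl}cyclohexa-2,5-diene-1,4-dione | C=C1CCC[C@H]2[C@](C)(CC3=C(O)C(=O)C=C(OC)C3=O)[C@H](C)CC[C@@]12C | target

**Totals and risks**

Total step count: 14. Longest linear sequence: 14 steps (1 to 25); 5 and 15 enter as purchased compounds.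

Steps most likely to fail:

Step 7. Oxidation may go to the wrong site: electron transfer from the tetramethoxyarene or hydrogen abstraction at the benzylic CH2 may compete with allylic abstraction, and oxygen may be delivered to the neopentyl allyl terminus. The fallback sets out from 9 and returns at 14 by a Wharton transposition instead of a C–H oxidation. Ketone 9 is methylated at its only enolisable carbon (LDA, MeI, THF, –78 °C) to give (2R,3R,6RS)-2,3,6-trimethyl-2-(ArCH2)cyclohexan-1-one F1. This is converted (LDA, Me3SiCl) into its trimethylsilyl enol ether F2 and dehydrogenated with Pd(OAc)2 in MeCN (Saegusa oxidation) to (5R,6R)-2,5,6-trimethyl-6-(ArCH2)cyclohex-2-en-1-one F3. Nucleophilic epoxidation (H2O2, NaOH, MeOH, 0 °C) gives the epoxy ketone (3R,4R)-1,3,4-trimethyl-3-(ArCH2)-7-oxabicyclo[4.1.0]heptan-2-one F4. Hydrazine hydrate with catalytic acetic acid then gives the transposed allylic alcohol (4R,5R)-2,4,5-trimethyl-4-(ArCH2)cyclohex-2-en-1-ol F5, which MnO2 in CH2Cl2 oxidises to 14.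

Step 11. The silyl group may be lost by protonolysis before the carbon–carbon bond forms, or attack by the congested tetrasubstituted enol carbon may be so slow that the activated alkyne is hydrated instead. The fallback sets out from 14 and returns at 21 and replaces alkyne activation by an oxidative enolate–alkene coupling. Conjugate addition of pent-4-enylmagnesium bromide under the conditions of step 8 gives trimethyl{[(3S,4R,5R)-2,4,5-trimethyl-3-(pent-4-en-1-yl)-4-(ArCH2)cyclohex-1-en-1-yl]oxy}silane F6. Treatment with Pd(OAc)2 (1 equiv) in MeCN forms the divalent palladium enolate at the same carbon, 6-exo-trig carbopalladation of the terminal alkene follows, and β-hydride elimination from the only β-hydrogen gives the exocyclic methylene of 21.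

Step 12. Hydrazone formation at the ketone next to the quaternary carbon may be slow, the exocyclic double bond may migrate into the ring in hot base, and diimide formed from hydrazine and traces of oxygen may reduce the alkene. The fallback sets out from 21 and returns at 23 and uses a hydride reduction below 70 °C. Condensation with TsNHNH2 (EtOH, cat. HCl, reflux) gives N'-[(3R,4R,4aS,8aR)-3,4,8a-trimethyl-8-methylidene-4-(ArCH2)octahydronaphthalen-1(2H)-ylidene]-4-methylbenzenesulfonohydrazide F7. Reduction with catecholborane (CHCl3, 0 °C) and decomposition of the adduct with NaOAc·3H2O at reflux gives 23.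

Further compounds
F1 | step 7 | (2R,3R,6RS)-2,3,6-trimethyl-2-[(2,3,5,6-tetramethoxyphenyl)methyl]cyclohexan-1-one | O=C1[C@](C)(Cc2c(OC)c(OC)cc(OC)c2OC)[C@H](C)CCC1C
F2 | step 7 | trimethyl({(5R,6R)-2,5,6-trimethyl-6-[(2,3,5,6-tetramethoxyphenyl)methyl]cyclohex-1-en-1-yl}oxy)silane | CC1=C(O[Si](C)(C)C)[C@](C)(Cc2c(OC)c(OC)cc(OC)c2OC)[C@H](C)CC1
F3 | step 7 | (5R,6R)-2,5,6-trimethyl-6-[(2,3,5,6-tetramethoxyphenyl)methyl]cyclohex-2-en-1-one | O=C1[C@](C)(Cc2c(OC)c(OC)cc(OC)c2OC)[C@H](C)CC=C1C
F4 | step 7 | (3R,4R)-1,3,4-trimethyl-3-[(2,3,5,6-tetramethoxyphenyl)methyl]-7-oxabicyclo[4.1.0]heptan-2-one (epoxide diastereomers) | O=C1[C@](C)(Cc2c(OC)c(OC)cc(OC)c2OC)[C@H](C)CC3OC13C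
F5 | step 7 | (4R,5R)-2,4,5-trimethyl-4-[(2,3,5,6-tetramethoxyphenyl)methyl]cyclohex-2-en-1-ol (C-1 epimers) | CC1=C[C@](C)(Cc2c(OC)c(OC)cc(OC)c2OC)[C@H](C)CC1O
F6 | step 11 | trimethyl({(3S,4R,5R)-2,4,5-trimethyl-3-(pent-4-en-1-yl)-4-[(2,3,5,6-tetramethoxyphenyl)methyl]cyclohex-1-en-1-yl}oxy)silane | C[Si](C)(C)OC1=C(C)[C@@H](CCCC=C)[C@](C)(Cc2c(OC)c(OC)cc(OC)c2OC)[C@H](C)C1
F7 | step 12 | N'-{(3R,4R,4aS,8aR)-3,4,8a-trimethyl-8-methylidene-4-[(2,3,5,6-tetramethoxyphenyl)methyl]octahydronaphthalen-1(2H)-ylidene}-4-methylbenzenesulfonohydrazide | C=C1CCC[C@H]2[C@](C)(Cc3c(OC)c(OC)cc(OC)c3OC)[C@H](C)CC(=NNS(=O)(=O)c4ccc(C)cc4)[C@@]12C
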